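**Plan**

1. Retrosynthetic cuts, in order: the ester bond O8–C1'; the vinyl group together with O8–H, back to a γ-lactone C10–C1(=O)–O8; the two exocyclic methylenes (C3, C13), back to CH2 groups next to carbonyls; the ring bond C5–C10; then C8–C9 and C5=C4, which leads to (2R,3S)-isocitric acid lactone (C5, C6, C7, C8, C11, C12).
2. Enabling feature: on the cyclohexane C5–C10 the vinyl group of the quaternary carbon C10 and the oxygen on C8 are 1,3-cis, so the vinyl CH can be carried as a lactone carbonyl bound to O8. The resulting five-membered α-methylene lactone gives C10 as a tertiary enolate when hydride adds to its CH2, and C5, which is β to the oxidised carbon C15, is the β-carbon of an enoate.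
3. Forward order: isocitrate lactone (lactone A) → the C5 and C8 carboxyls told apart through the cyclic anhydride → enoate on C6 and α-methylene lactone B on C7 → copper hydride-triggered reductive Michael cyclisation closes the carbocycle → double α-methylenation → lactone A opened and silylated → lactone B reduced and methylenated to vinyl plus free 8-OH → acylation → desilylation.
4. Stereochemistry: C6 and C7 from the chiral pool; C8 from Felkin–Anh allylation; C10 from the lactone tether; C5 from the chair transition state of the cyclisation; C3' from (R)-3-hydroxy-γ-butyrolactone.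

Key step: step 7

Locants (elemane numbering, used for all intermediates): ring C5–C10 with C10 quaternary; C1=C2 vinyl and C14 methyl on C10; C4(=C3)–C15 on C5; O6 on C6; C11(=C13)–C12 on C7; O8 on C8; C1'–C4' in the acyl group; β is the ring face of C14, α the other face. The target is 10β-methyl, 10α-vinyl, 5α-C4, 6β-OH, 7β-C11, 8α-O-acyl (5S,6S,7S,8S,10S,3'R).

Assumption: potassium hydrogen (2R,3S)-isocitrate, methyl 2-(bromomethyl)prop-2-enoate and (R)-3-hydroxy-γ-butyrolactone are taken as commercial starting materials; everything else is a reagent.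

**Route**

Step 1
Reactants: 1 potassium hydrogen (2R,3S)-isocitrate
Product: 2 (2R,3S)-isocitric acid lactone anhydride (cis-fused tetrahydrofuro[3,4-b]furan-2,4,6-trione; lactone A is O6–C12)
Conditions: HCl (1.0 equiv, 4 M in dioxane), then Ac2O, 90 °C, evaporation
Reagents that add atoms: none
Why: acid-driven γ-lactonisation of 6-OH onto C12 and dehydration of the cis 5,8-diacid to the cyclic anhydride (anhydride formation) should set C12 apart from C5 and C8 without touching C6 or C7.

Step 2
Reactants: 2 (2R,3S)-isocitric acid lactone anhydride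
Product: 3 (2R,3S)-2-[(ethylsulfanyl)carbonyl]-5-oxooxolane-3-carboxylic acid
Conditions: EtSH (1.1 equiv), pyridine, DMAP (cat.), CH2Cl2, −20 → 0 °C
Reagents that add atoms: ethanethiol CCS
Why: regioselective thiolysis of the anhydride should occur at the C5 carbonyl, the more electrophilic one because it sits next to the acyloxy-bearing C6, as is known for O-acylmalic anhydrides.

Step 3
Reactants: 3 (2R,3S)-2-[(ethylsulfanyl)carbonyl]-5-oxooxolane-3-carboxylic acid
Product: 4 (2R,3S)-2-formyl-5-oxooxolane-3-carboxylic acid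
Conditions: Et3SiH (4 equiv), Pd/C (10% Pd, 5 mol%), acetone, rt
Reagents that add atoms: none
Why: the Fukuyama reduction should convert the thioester into the aldehyde under neutral conditions that spare the lactone, the free acid and the stereocentre C6.

Step 4
Reactants: 4 (2R,3S)-2-formyl-5-oxooxolane-3-carboxylic acid
Product: 5 (2S,3S)-2-[(E)-3-tert-butoxy-3-oxoprop-1-enyl]-5-oxooxolane-3-carboxylic acid
Conditions: Ph3P=CHCO2tBu (2.2 equiv), CH2Cl2, 0 °C → rt; work-up at pH 3
Reagents that add atoms: tert-butyl 2-(triphenylphosphoranylidene)acetate CC(C)(C)OC(=O)C=P(c1ccccc1)(c1ccccc1)c1ccccc1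
Why: Wittig olefination with a stabilised ylide should give the (E)-enoate C5=C4–C15, the later Michael acceptor, the second equivalent of ylide acting as base for the acid.

Step 5
Reactants: 5 (2S,3S)-2-[(E)-3-tert-butoxy-3-oxoprop-1-enyl]-5-oxooxolane-3-carboxylic acid
Product: 7 tert-butyl (E)-3-[(2S,3S)-3-formyl-5-oxooxolan-2-yl]prop-2-enoate, via acid chloride 6 (not isolated)
Conditions: Me2C=C(Cl)NMe2 (Ghosez reagent), CH2Cl2, 0 °C; then LiAlH(OtBu)3 (1.05 equiv), THF, −78 °C
Reagents that add atoms: none
Why: neutral acid chloride formation followed by reduction of the acyl chloride with the hindered hydride LiAlH(OtBu)3 should stop at the aldehyde and leave lactone, enoate and tert-butyl ester untouched.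

Step 6
Reactants: 7 tert-butyl (E)-3-[(2S,3S)-3-formyl-5-oxooxolan-2-yl]prop-2-enoate; 8 methyl 2-(bromomethyl)prop-2-enoate
Product: 10 tert-butyl (E)-3-[(2S,3R)-3-[(2S)-4-methylidene-5-oxooxolan-2-yl]-5-oxooxolan-2-yl]prop-2-enoate, via hydroxy ester 9 (not isolated)
Conditions: Zn dust, sat. aq. NH4Cl/THF, 0 °C → rt; then PPTS (cat.), toluene, 60 °C
Reagents that add atoms: none
Why: Barbier allylation with the 2-(methoxycarbonyl)allylzinc reagent followed by lactonisation should build α-methylene lactone B, C8 being set by Felkin–Anh attack anti to the C6 branch (7,8-syn, reinforced by 1,3-anti induction from O6), while the equilibrating acid funnels the hydroxy ester into the dilactone in which O6 and O8 are both acylated.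

Step 7
Reactants: 10 tert-butyl (E)-3-[(2S,3R)-3-[(2S)-4-methylidene-5-oxooxolan-2-yl]-5-oxooxolan-2-yl]prop-2-enoate
Product: 13 tricyclic dilactone tert-butyl ester (ring C5–C10; 10β-methyl; 5α-CH2CO2tBu; lactone A O6–C12 cis-fused on the β face at C6/C7; lactone B C1–O8 bridging the α face at C10/C8), via lactone copper enolate 11 (not isolated), via cyclised ester copper enolate 12 (not isolated)
Conditions: [(Ph3P)CuH]6 (0.5 equiv of the hexamer), degassed toluene, −40 °C → rt; then sat. aq. NH4Cl
Reagents that add atoms: none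
Why: Copper hydride should add hydride to the unhindered exocyclic CH2 (C14) of lactone B in preference to the β-branched tert-butyl enoate, which gives regiospecifically the tertiary copper enolate at C10 (base could not form it next to the more acidic C11H2 of lactone A); this enolate adds to C5 of the enoate in an intramolecular Michael reaction and the resulting ester enolate is protonated on work-up. The closest known reaction type is the copper hydride-mediated reductive Michael cyclisation of tethered bis-acceptors. The cyclohexane C5–C10 is closed in the 6-exo-trig mode, which at the same time makes lactone B the two-atom bridge of a 6-oxabicyclo[3.2.1]octan-7-one. The quaternary centre C10 is fixed by the tether, because C10 can reach C5 only on the face of lactone B that carries C7, so C1 and O8 end up cis (α) and the new methyl β. C5 is set by the chair transition state imposed by that bridge, in which the enoate lies equatorial (α) to avoid the axial C11H2 of lactone A on C7 and keeps H6 eclipsed with C5=C4 (A(1,3) strain). The step needs chemoselective hydride delivery, secured by the difference between a 1,1-disubstituted and a β-branched acceptor, and a Michael addition faster than enolate protonation, secured by exclusion of proton sources.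

Step 8
Reactants: 13 tricyclic dilactone tert-butyl ester
Product: 16 bis(methylidene) tricycle (as 13 but C11=C13H2 plus C4=C3H2), via bis-Mannich base 14 (not isolated), via bis-ammonium iodide 15 (not isolated)
Conditions: LiN(iPr)2 (2.4 equiv), THF, −78 °C; CH2=NMe2+ I− (4 equiv), −78 °C → rt; then MeI, MeOH/CH2Cl2, rt; then NaHCO3 (aq), CH2Cl2, rt
Reagents that add atoms: N,N-dimethylmethaniminium iodide (Eschenmoser's salt) C=[N+](C)C.[I-]
Why: a double Mannich reaction of the only two enolisable CH2 groups (C11 of lactone A and C4 of the ester; lactone B has no α-hydrogen) followed by Hofmann-type elimination of the quaternised amines should install both exocyclic methylenes in one operation.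

Step 9
Reactants: 16 bis(methylidene) tricycle
Product: 19 seco acid (6β-OSiEt3; 12-CO2H on C11=C13; lactone B intact; tert-butyl 15-ester), via lithium hydroxy carboxylate 17 (not isolated), via silyl ester 18 (not isolated)
Conditions: LiOH·H2O (1.1 equiv), THF/H2O, 0 °C; evaporation; Et3SiCl (3 equiv), imidazole, DMAP (cat.), DMF, 0 °C → rt; then pH 5 phosphate buffer/THF, 0 °C
Reagents that add atoms: lithium hydroxide [Li+].[OH-]; chlorotriethylsilane CC[Si](Cl)(CC)CC
Why: in this lactone opening and silylation sequence saponification should occur selectively at the unhindered fused lactone A (lactone B is bridged and neopentyl-like, the tert-butyl ester is inert to hydroxide), silylation protects O6 before relactonisation, and the labile silyl ester is hydrolysed on buffered work-up.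

Step 10
Reactants: 19 seco acid
Product: 20 lactol acid (C1 hemiacetal bridged to O8; 15-OH; 12-CO2H; 6β-OSiEt3)
Conditions: iBu2AlH (6 equiv), CH2Cl2, −78 → −30 °C; KNaC4H4O6 (Rochelle salt) work-up at pH 5
Reagents that add atoms: none
Why: in this iBu2AlH reduction the carboxylic acid is masked in situ as its aluminium carboxylate, the bridged lactone should stop at the lactol as a stable tetrahedral aluminate, and the tert-butyl acrylate is reduced 1,2 to the allylic alcohol C15.

Step 11
Reactants: 20 lactol acid
Product: 21 8α,15-dihydroxy-6β-(triethylsilyloxy)elema-1,3,11(13)-trien-12-oic acid (10β-methyl; 10α-vinyl; 5α-C4; 7β-C11)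
Conditions: Ph3PCH3Br (8 equiv), KOtBu (7.5 equiv), THF, 0 → 45 °C; work-up at pH 5
Reagents that add atoms: methyltriphenylphosphonium bromide C[P+](c1ccccc1)(c1ccccc1)c1ccccc1.[Br-]
Why: Wittig methylenation of the lactol through its open hydroxy aldehyde should turn C1 into the vinyl group and set 8-OH free, the carboxylate and alkoxides being spectators and C10 unable to epimerise.

Step 12
Reactants: 21 8α,15-dihydroxy-6β-(triethylsilyloxy)elema-1,3,11(13)-trien-12-oic acid
Product: 22 triisopropylsilyl 8α-hydroxy-6β-(triethylsilyloxy)-15-(triisopropylsilyloxy)elema-1,3,11(13)-trien-12-oate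
Conditions: iPr3SiCl (2.4 equiv), imidazole, DMF, 0 °C → rt
Reagents that add atoms: chlorotri(propan-2-yl)silane CC(C)[Si](Cl)(C(C)C)C(C)C
Why: silylation should be selective for the carboxylic acid (silyl ester) and the primary allylic 15-OH, because the secondary 8-OH, flanked by C7 and syn to the vinyl group, does not react with the bulky silyl chloride.

Step 13
Reactants: 23 (R)-3-hydroxy-γ-butyrolactone [(4R)-4-hydroxyoxolan-2-one]
Product: 26 (R)-3-hydroxy-2-methylidene-γ-butyrolactone [(4R)-4-hydroxy-3-methylideneoxolan-2-one], via Mannich base 24 (not isolated), via ammonium iodide 25 (not isolated)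
Conditions: LiN(iPr)2 (2.2 equiv), THF, −78 °C; CH2=NMe2+ I−, −78 → 0 °C; sat. aq. NH4Cl; then MeI, MeOH, rt; then NaHCO3 (aq), CH2Cl2
Reagents that add atoms: N,N-dimethylmethaniminium iodide (Eschenmoser's salt) C=[N+](C)C.[I-]
Why: the alkoxide enolate dianion of the β-hydroxy lactone (the alkoxide is too poor a leaving group for β-elimination) should undergo the Mannich reaction, and Hofmann-type elimination then gives the α-methylene lactone without touching the carbinol stereocentre.

Step 14
Reactants: 26 (R)-3-hydroxy-2-methylidene-γ-butyrolactone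
Product: 29 (3R)-2-methylidene-3,4-bis(triethylsilyloxy)butanoic acid, via lithium dihydroxy carboxylate 27 (not isolated), via tris-silyl compound 28 (not isolated)
Conditions: LiOH·H2O (1.05 equiv), THF/H2O, 0 °C; evaporation; Et3SiCl (4 equiv), imidazole, DMF, 0 °C; then pH 5 phosphate buffer/THF
Reagents that add atoms: lithium hydroxide [Li+].[OH-]; chlorotriethylsilane CC[Si](Cl)(CC)CC
Why: the same lactone opening and silylation sequence as in step 9 should give the open-chain acid with both hydroxyls silylated, so that it can no longer relactonise.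

Step 15
Reactants: 22 triisopropylsilyl 8α-hydroxy-6β-(triethylsilyloxy)-15-(triisopropylsilyloxy)elema-1,3,11(13)-trien-12-oate; 29 (3R)-2-methylidene-3,4-bis(triethylsilyloxy)butanoic acid
Product: 31 fully silylated target (8α-ester of 22 with the acyl group of 29), via mixed anhydride 30 (not isolated)
Conditions: 29 (2 equiv), 2,4,6-trichlorobenzoyl chloride, Et3N, toluene, rt; then 22, DMAP (3 equiv), toluene, rt → 50 °C
Reagents that add atoms: none
Why: Yamaguchi esterification through the mixed anhydride should acylate the only free hydroxyl (8α-OH), and no stereocentre is at risk because the acid has no α-hydrogen.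

Step 16
Reactants: 31 fully silylated target
Product: 32 (5S,6S,7S,8S,10S)-6,15-dihydroxy-8-[(3R)-3,4-dihydroxy-2-methylidenebutanoyloxy]elema-1,3,11(13)-trien-12-oic acid (target CNP0348657.4)
Conditions: Bu4NF (10 equiv), AcOH (10 equiv), THF, 0 °C → rt; work-up at pH 5, reversed-phase chromatography
Reagents that add atoms: none
Why: buffered fluoride desilylation should remove the silyl ester and the four silyl ethers near neutral pH, where the carboxylate does not lactonise onto 6-OH and the dihydroxyacyl group is not lost by alkoxide-induced lactonisation.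

**Compound list**

1 | potassium hydrogen (2R,3S)-isocitrate | OC(=O)[C@@H](CC(=O)O)[C@@H](O)C(=O)[O-].[K+] | starting material
2 | (2R,3S)-isocitric acid lactone anhydride | O=C1[C@@H](CC(=O)O2)[C@@H]2C(=O)O1 | intermediate
3 | (2R,3S)-2-[(ethylsulfanyl)carbonyl]-5-oxooxolane-3-carboxylic acid | OC(=O)[C@@H](CC(=O)O2)[C@@H]2C(=O)SCC | intermediate
4 | (2R,3S)-2-formyl-5-oxooxolane-3-carboxylic acid | OC(=O)[C@@H](CC(=O)O2)[C@@H]2C=O | intermediate
5 | (2S,3S)-2-[(E)-3-tert-butoxy-3-oxoprop-1-enyl]-5-oxooxolane-3-carboxylic acid | OC(=O)[C@@H](CC(=O)O2)[C@@H]2/C=C/C(=O)OC(C)(C)C | intermediate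
6 | tert-butyl (E)-3-[(2S,3S)-3-(chlorocarbonyl)-5-oxooxolan-2-yl]prop-2-enoate | ClC(=O)[C@@H](CC(=O)O2)[C@@H]2/C=C/C(=O)OC(C)(C)C | intermediate
7 | tert-butyl (E)-3-[(2S,3S)-3-formyl-5-oxooxolan-2-yl]prop-2-enoate | O=C[C@@H](CC(=O)O2)[C@@H]2/C=C/C(=O)OC(C)(C)C | intermediate
8 | methyl 2-(bromomethyl)prop-2-enoate | C=C(CBr)C(=O)OC | starting material
9 | methyl (4S)-4-[(2S,3R)-2-[(E)-3-tert-butoxy-3-oxoprop-1-enyl]-5-oxooxolan-3-yl]-4-hydroxy-2-methylidenebutanoate | C=C(C(=O)OC)C[C@H](O)[C@@H](CC(=O)O2)[C@@H]2/C=C/C(=O)OC(C)(C)C | intermediate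
10 | tert-butyl (E)-3-[(2S,3R)-3-[(2S)-4-methylidene-5-oxooxolan-2-yl]-5-oxooxolan-2-yl]prop-2-enoate | C=C1C[C@H](OC1=O)[C@@H](CC(=O)O2)[C@@H]2/C=C/C(=O)OC(C)(C)C | intermediate
11 | copper enolate of lactone B of 10 after hydride addition to C14 | CC1=C(O[Cu])O[C@@H](C1)[C@@H](CC(=O)O2)[C@@H]2/C=C/C(=O)OC(C)(C)C | intermediate
12 | cyclised copper enolate of the tert-butyl ester (C4=C15) | O=C2[C@]1(C)C[C@H](O2)[C@@H](CC(=O)O3)[C@@H]3[C@@H]1C=C(O[Cu])OC(C)(C)C | intermediate
13 | tricyclic dilactone tert-butyl ester (10β-methyl; 5α-CH2CO2tBu; lactone A β-fused at C6/C7; lactone B α-bridging C10/C8) | O=C2[C@]1(C)C[C@H](O2)[C@@H](CC(=O)O3)[C@@H]3[C@@H]1CC(=O)OC(C)(C)C | intermediate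
14 | bis-Mannich base of 13 (CH2NMe2 on C11 and on C4; epimers at these carbons) | O=C2[C@]1(C)C[C@H](O2)[C@@H](C(CN(C)C)C(=O)O3)[C@@H]3[C@@H]1C(CN(C)C)C(=O)OC(C)(C)C | intermediate
15 | bis(trimethylammonium) diiodide of 14 | O=C2[C@]1(C)C[C@H](O2)[C@@H](C(C[N+](C)(C)C)C(=O)O3)[C@@H]3[C@@H]1C(C[N+](C)(C)C)C(=O)OC(C)(C)C.[I-].[I-] | intermediate
16 | bis(methylidene) tricycle (C11=C13H2 and C4=C3H2) | O=C2[C@]1(C)C[C@H](O2)[C@@H](C(=C)C(=O)O3)[C@@H]3[C@@H]1C(=C)C(=O)OC(C)(C)C | intermediate
17 | lithium 6β-hydroxy 12-carboxylate from opening of lactone A | O=C2[C@]1(C)C[C@H](O2)[C@@H](C(=C)C(=O)[O-])[C@@H](O)[C@@H]1C(=C)C(=O)OC(C)(C)C.[Li+] | intermediate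
18 | triethylsilyl ester 6β-triethylsilyl ether | O=C2[C@]1(C)C[C@H](O2)[C@@H](C(=C)C(=O)O[Si](CC)(CC)CC)[C@@H](O[Si](CC)(CC)CC)[C@@H]1C(=C)C(=O)OC(C)(C)C | intermediate
19 | seco acid (6β-OSiEt3; 12-CO2H; lactone B; tert-butyl 15-ester) | O=C2[C@]1(C)C[C@H](O2)[C@@H](C(=C)C(=O)O)[C@@H](O[Si](CC)(CC)CC)[C@@H]1C(=C)C(=O)OC(C)(C)C | intermediate
20 | lactol acid (C1 hemiacetal to O8; 15-OH; 12-CO2H; 6β-OSiEt3) | OC2[C@]1(C)C[C@H](O2)[C@@H](C(=C)C(=O)O)[C@@H](O[Si](CC)(CC)CC)[C@@H]1C(=C)CO | intermediate
21 | 8α,15-dihydroxy-6β-(triethylsilyloxy)elema-1,3,11(13)-trien-12-oic acid (10β-methyl; 10α-vinyl; 5α-C4; 7β-C11) | C=C[C@]1(C)C[C@H](O)[C@@H](C(=C)C(=O)O)[C@@H](O[Si](CC)(CC)CC)[C@@H]1C(=C)CO | intermediate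
22 | triisopropylsilyl 8α-hydroxy-6β-(triethylsilyloxy)-15-(triisopropylsilyloxy)elema-1,3,11(13)-trien-12-oate | C=C[C@]1(C)C[C@H](O)[C@@H](C(=C)C(=O)O[Si](C(C)C)(C(C)C)C(C)C)[C@@H](O[Si](CC)(CC)CC)[C@@H]1C(=C)CO[Si](C(C)C)(C(C)C)C(C)C | intermediate
23 | (R)-3-hydroxy-γ-butyrolactone | O=C1C[C@@H](O)CO1 | starting material
24 | Mannich base of 23 (CH2NMe2 on C2) | O=C1C(CN(C)C)[C@@H](O)CO1 | intermediate
25 | trimethylammonium iodide of 24 | O=C1C(C[N+](C)(C)C)[C@@H](O)CO1.[I-] | intermediate
26 | (R)-3-hydroxy-2-methylidene-γ-butyrolactone | O=C1C(=C)[C@@H](O)CO1 | intermediate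
27 | lithium (3R)-3,4-dihydroxy-2-methylidenebutanoate | [Li+].[O-]C(=O)C(=C)[C@@H](O)CO | intermediate
28 | triethylsilyl (3R)-2-methylidene-3,4-bis(triethylsilyloxy)butanoate | CC[Si](CC)(CC)OC(=O)C(=C)[C@@H](O[Si](CC)(CC)CC)CO[Si](CC)(CC)CC | intermediate
29 | (3R)-2-methylidene-3,4-bis(triethylsilyloxy)butanoic acid | OC(=O)C(=C)[C@@H](O[Si](CC)(CC)CC)CO[Si](CC)(CC)CC | intermediate
30 | mixed anhydride of 29 with 2,4,6-trichlorobenzoic acid | C=C(C(=O)OC(=O)c1c(Cl)cc(Cl)cc1Cl)[C@@H](O[Si](CC)(CC)CC)CO[Si](CC)(CC)CC | intermediate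
31 | fully silylated target (6β-OSiEt3; 15-OSi(iPr)3; 12-CO2Si(iPr)3; 3',4'-bis-OSiEt3) | C=C[C@]1(C)C[C@H](OC(=O)C(=C)[C@@H](O[Si](CC)(CC)CC)CO[Si](CC)(CC)CC)[C@@H](C(=C)C(=O)O[Si](C(C)C)(C(C)C)C(C)C)[C@@H](O[Si](CC)(CC)CC)[C@@H]1C(=C)CO[Si](C(C)C)(C(C)C)C(C)C | intermediate
32 | (5S,6S,7S,8S,10S)-6,15-dihydroxy-8-[(3R)-3,4-dihydroxy-2-methylidenebutanoyloxy]elema-1,3,11(13)-trien-12-oic acid | C=C[C@]1(C)C[C@H](OC(=O)C(=C)[C@@H](O)CO)[C@@H](C(=C)C(=O)O)[C@@H](O)[C@@H]1C(=C)CO | target

**Count**

Total steps: 16. Longest linear sequence: 14 steps (steps 1–12, 15 and 16); steps 13 and 14 make the acyl fragment.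

**Steps most likely to fail**

Step 7. Hydride may be delivered to the tert-butyl enoate instead of lactone B, or the C10 enolate may be protonated before it cyclises, giving reduced, uncyclised material. The fallback sets out from 10 and replaces hydride by a sulfur nucleophile that can add only to the exocyclic methylene. PhSLi (from PhSH and BuLi), THF, −78 → 0 °C should give, by sulfa-Michael addition, the lactone lithium enolate F1. This closes the same ring by intramolecular Michael addition to the cyclised lithium ester enolate F2, which after NH4Cl is the 14-(phenylsulfanyl) tricycle F3. Raney nickel (Ni), EtOH, rt then removes sulfur (no C=C bond is present at this stage) and the route is rejoined at 13.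

Step 6. Facial selectivity in the addition to the α-branched aldehyde may be poor, and the aldehyde α-carbon C7 may epimerise before addition. The fallback sets out from 7 and uses catalyst-controlled allylboration in place of the zinc reagent. Methyl 2-[(4,4,5,5-tetramethyl-1,3,2-dioxaborolan-2-yl)methyl]prop-2-enoate and a chiral BINOL-derived phosphoric acid (TRIP, the enantiomer that reinforces the Felkin–Anh face, found by running both) in toluene at −30 °C should give, through a closed six-membered transition state under non-basic conditions, the pinacolboryl ether of the hydroxy ester F4. This is hydrolysed on work-up to 9, and PPTS closes it to 10, where the route is rejoined.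

Step 16. The liberated γ-hydroxy acid may lactonise onto 6-OH during deprotection or isolation, or the dihydroxyacyl group may be lost when its alkoxide cyclises. The fallback sets out from 31 and makes the lactone on purpose. HF·pyridine, THF, rt should desilylate and close the cis 12,6-lactone, giving the robust lactone tetraol F5, which can be purified without pH control. LiOH (1.0 equiv), THF/H2O, −10 °C should then open the activated α-methylene γ-lactone much faster than the hindered secondary acrylate ester, giving the lithium carboxylate of the target F6. AcOH (1.0 equiv) sets free 32, where the route is rejoined.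

**Further compounds**

F1 | step 7 | lactone lithium enolate of the phenylsulfanyl adduct of 10 | [Li]OC1=C(CSc2ccccc2)C[C@H](O1)[C@@H](CC(=O)O3)[C@@H]3/C=C/C(=O)OC(C)(C)C
F2 | step 7 | cyclised lithium ester enolate | O=C2[C@]1(CSc3ccccc3)C[C@H](O2)[C@@H](CC(=O)O4)[C@@H]4[C@@H]1C=C(O[Li])OC(C)(C)C
F3 | step 7 | 14-(phenylsulfanyl) analogue of 13 | O=C2[C@]1(CSc3ccccc3)C[C@H](O2)[C@@H](CC(=O)O4)[C@@H]4[C@@H]1CC(=O)OC(C)(C)C
F4 | step 6 | pinacolboryl ether of 9 | C=C(C(=O)OC)C[C@H](OB1OC(C)(C)C(C)(C)O1)[C@@H](CC(=O)O2)[C@@H]2/C=C/C(=O)OC(C)(C)C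
F5 | step 16 | 12,6-lactone of the target | C=C[C@]1(C)C[C@H](OC(=O)C(=C)[C@@H](O)CO)[C@@H](C(=C)C(=O)O2)[C@@H]2[C@@H]1C(=C)CO
F6 | step 16 | lithium carboxylate of the target | C=C[C@]1(C)C[C@H](OC(=O)C(=C)[C@@H](O)CO)[C@@H](C(=C)C(=O)[O-])[C@@H](O)[C@@H]1C(=C)CO.[Li+]
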